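The route rests on disconnecting the methoxy-trimethylcyclohexenedione ring at two bonds: the bond from the spiro carbon to the ketone carbonyl flanked by CMe2, and the bond from the enone carbonyl to the C-methyl carbon. The key step, a one-flask (3+3) acylation/Dieckmann annulation, joins a spirocyclic acid chloride to the enolate of methyl 2,2-dimethyl-3-oxopentanoate. It closes the six-membered triketone ring and creates the quaternary spiro stereocentre anti to the neighbouring isopropyl group. It exploits the C(=O)–C(spiro)–C(=O) unit of the cyclohexenedione ring, a masked 1,3,5-trione. The precursor acid comes from (+)-β-pinene through face-selective vinyl conjugate addition, Ireland–Claisen chirality transfer and ring-closing metathesis.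

Key step: step 11

Assumption: the pinane of the target belongs to the (1R,5R)-β-pinene series, and (1R,5R)-(+)-β-pinene is taken as a purchasable starting material (it is also reachable from (+)-α-pinene by the known allylpotassium/borate isomerisation).

Step 1
Reactants: 1 (1R,5R)-(+)-β-pinene
Product: 3 (1S,5R)-(−)-nopinone, via secondary ozonide 2 (not isolated)
Conditions: O3, CH2Cl2, −78 °C; then Me2S, −78 °C to rt
Reagents that add atoms: ozone, [O-][O+]=O
Why: Criegee ozonolysis with reductive work-up cleaves only the exocyclic C=CH2 bond to the ketone and leaves both bridgehead stereocentres untouched.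

Step 2
Reactants: 3 (1S,5R)-(−)-nopinone; 4 Meldrum's acid
Product: 5 5-[(1S,5R)-6,6-dimethylbicyclo[3.1.1]heptan-2-ylidene]-2,2-dimethyl-1,3-dioxane-4,6-dione
Conditions: TiCl4 (2 equiv), pyridine (4 equiv), THF, 0 °C to rt
Reagents that add atoms: none
Why: Knoevenagel condensation under TiCl4/pyridine activation, which is forcing enough for an α-branched cyclohexanone; the acceptor is symmetric, so no alkene geometry and no stereocentre arise.

Step 3
Reactants: 5 nopinylidene Meldrum's acid
Product: 6 5-[(1S,2R,5R)-2-ethenyl-6,6-dimethylbicyclo[3.1.1]heptan-2-yl]-2,2-dimethyl-1,3-dioxane-4,6-dione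
Conditions: CH2=CHMgBr (1.5 equiv), CuI (10 mol %), THF, −40 to 0 °C; then 1 M HCl
Reagents that add atoms: vinylmagnesium bromide, C=C[Mg]Br
Why: Copper-catalysed conjugate addition of a Grignard reagent to an alkylidene Meldrum's acid; the nucleophile should attack pinane C-2 from the CH2-bridge face, anti to the CMe2 bridge, which sets the quaternary stereocentre with vinyl anti and the malonyl carbon syn to the CMe2 bridge.

Step 4
Reactants: 6 vinyl adduct
Product: 7 2-[(1S,2R,5R)-2-ethenyl-6,6-dimethylbicyclo[3.1.1]heptan-2-yl]acetic acid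
Conditions: DMF/H2O (10:1), 110 °C
Reagents that add atoms: water, O
Why: Hydrolytic opening of the acylal followed by decarboxylation of the malonic acid (loss of acetone and CO2) gives the acetic acid side chain without touching the quaternary centre.

Step 5
Reactants: 8 (E)-5-methylhex-3-en-2-one
Product: 9 (2R,3E)-5-methylhex-3-en-2-ol
Conditions: (S)-2-methyl-CBS-oxazaborolidine (10 mol %), catecholborane (1.5 equiv), toluene, −78 °C
Reagents that add atoms: none
Why: Corey–Bakshi–Shibata reduction: the (S)-oxazaborolidine delivers hydride with the alkenyl group as the large substituent, which should give the (R)-allylic alcohol, and catecholborane at low temperature avoids hydroboration of the alkene.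

Step 6
Reactants: 7 vinyl acid; 9 (2R,3E)-5-methylhex-3-en-2-ol
Product: 10 (2R,3E)-5-methylhex-3-en-2-yl 2-[(1S,2R,5R)-2-ethenyl-6,6-dimethylbicyclo[3.1.1]heptan-2-yl]acetate
Conditions: DCC (1.2 equiv), DMAP (10 mol %), CH2Cl2, 0 °C to rt
Reagents that add atoms: none
Why: Steglich esterification acylates the alcohol oxygen, so the carbinol C–O bond and its (R) configuration are retained.

Step 7
Reactants: 10 allylic ester
Product: 13 (3S,4E)-2-[(1S,2R,5R)-2-ethenyl-6,6-dimethylbicyclo[3.1.1]heptan-2-yl]-3-(propan-2-yl)hex-4-enoic acid (C-2 epimer mixture), via silyl ketene acetal 11 (not isolated), via trimethylsilyl ester 12 (not isolated)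
Conditions: LiN(iPr)2 (1.3 equiv), Me3SiCl (1.5 equiv), THF, −78 °C, then 65 °C; then 1 M HCl
Reagents that add atoms: none
Why: Ireland–Claisen rearrangement: the silyl ketene acetal rearranges suprafacially through a chair transition state with the carbinol methyl group equatorial, so the (R) carbinol centre is transferred to the isopropyl-bearing carbon (3S) with an (E)-propenyl group; the α-carbon forms as an epimer mixture that is erased in step 11.

Step 8
Reactants: 13 Claisen acid
Product: 15 6,6-dimethyl-3'-(propan-2-yl)spiro[bicyclo[3.1.1]heptane-2,1'-cyclopentane]-2'-carboxylic acid (2'-epimer mixture), via cyclopentene acid 14 (not isolated)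
Conditions: second-generation Grubbs catalyst RuCl2(=CHPh)(PCy3)(H2IMes) (5 mol %), toluene, 80 °C; then Pd/C, H2 (3 atm), EtOAc, rt
Reagents that add atoms: none
Why: Ring-closing metathesis of the vinyl and propenyl groups closes the cyclopentene with loss of propene and the disubstituted alkene is then hydrogenated in the same flask; no stereocentre is formed or touched.

Step 9
Reactants: 16 methyl isobutyrate; 17 propionyl chloride
Product: 18 methyl 2,2-dimethyl-3-oxopentanoate
Conditions: LiN(iPr)2 (1.05 equiv), THF, −78 °C; then 17, −78 to 0 °C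
Reagents that add atoms: none
Why: Crossed Claisen acylation of the lithium ester enolate by the acid chloride; the product has no proton between its carbonyl groups, so it is not consumed by deprotonation.

Step 10
Reactants: 15 spiro acid
Product: 19 6,6-dimethyl-3'-(propan-2-yl)spiro[bicyclo[3.1.1]heptane-2,1'-cyclopentane]-2'-carbonyl chloride (2'-epimer mixture)
Conditions: (COCl)2 (1.5 equiv), DMF (cat.), CH2Cl2, 0 °C to rt; evaporate
Reagents that add atoms: oxalyl chloride, ClC(=O)C(=O)Cl
Why: Standard conversion of a hindered acid into its chloride through the Vilsmeier-type chloroiminium species; the labile α-centre is inconsequential.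

Step 11
Reactants: 19 spiro acid chloride; 18 methyl 2,2-dimethyl-3-oxopentanoate
Product: 21 cyclic trione (enol form; the target with OH in place of OCH3), via diketo ester 20 (not isolated)
Conditions: 18 (2.2 equiv), LiN(iPr)2 (2.2 equiv), THF, −78 °C; add 19, −78 to 0 °C; then LiN(iPr)2 (2.5 equiv), −78 °C to rt; then 1 M HCl
Reagents that add atoms: none
Why: The lithium enolate of 18 (its only enolisable position is the ethyl CH2) is C-acylated by 19, directly or through the derived ketene, to give diketonate 20; excess amide base then removes the methine proton on the cyclopentane, and the resulting dianion attacks the methyl ester and expels methoxide. The closest known reaction type is the crossed Claisen/Dieckmann sequence by which 3,5-dioxo esters are closed to cyclohexane-1,3,5-triones in polyketide-type phloroglucinol syntheses. The six-membered ring closes in the 6-(enolendo)-exo-trig mode, which Baldwin's rules favour. The new quaternary spiro stereocentre is controlled by the adjacent isopropyl-bearing carbon: the planar enolate carbon (both epimers of 19 converge on it) should be acylated on the cyclopentane face anti to isopropyl, placing the CMe2-flanked carbonyl trans and the C-methyl-flanked carbonyl cis to isopropyl as in the target, while the two pinane arms on the other neighbour (bridgehead CH and CH2) shield the two faces about equally. The step needs C- over O-acylation in the ring closure and this facial selectivity; the first is secured because an enol lactone from O-attack is reopened by methoxide whereas the C-acylated product leaves the equilibrium as its stabilised trione enolate, and the second by the 1,2-relationship to the isopropyl group.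

Step 12
Reactants: 21 cyclic trione
Product: 22 CNP0307059.1
Conditions: HC(OMe)3 (3 equiv), TsOH·H2O (10 mol %), MeOH, 50 °C
Reagents that add atoms: trimethyl orthoformate, COC(OC)OC
Why: Acid-catalysed enol etherification of the vinylogous acid under thermodynamic control: the enol carbonyl flanked by CMe2 is far less congested than the one flanked by the spiro carbon, so the methoxy group should settle next to CMe2, and the two regioisomers can equilibrate through the common protonated intermediate.

Compound list
1 | (1R,5R)-(+)-β-pinene, (1R,5R)-6,6-dimethyl-2-methylidenebicyclo[3.1.1]heptane | C=C1CC[C@@H]2C[C@H]1C2(C)C | starting material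
2 | secondary ozonide of 1 (1,2,4-trioxolane spiro-fused at pinane C-2, bridgeheads as in 1, either configuration at the spiro carbon) | C1OOC2(O1)CC[C@@H]3C[C@H]2C3(C)C | intermediate
3 | (1S,5R)-(−)-nopinone, (1S,5R)-6,6-dimethylbicyclo[3.1.1]heptan-2-one | O=C1CC[C@@H]2C[C@H]1C2(C)C | intermediate
4 | Meldrum's acid, 2,2-dimethyl-1,3-dioxane-4,6-dione | CC1(C)OC(=O)CC(=O)O1 | starting material
5 | 5-[(1S,5R)-6,6-dimethylbicyclo[3.1.1]heptan-2-ylidene]-2,2-dimethyl-1,3-dioxane-4,6-dione | CC1(C)OC(=O)C(=C2CC[C@@H]3C[C@H]2C3(C)C)C(=O)O1 | intermediate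
6 | 5-[(1S,2R,5R)-2-ethenyl-6,6-dimethylbicyclo[3.1.1]heptan-2-yl]-2,2-dimethyl-1,3-dioxane-4,6-dione (vinyl anti to the CMe2 bridge) | CC1(C)OC(=O)C(C(=O)O1)[C@@]1(C=C)CC[C@@H]2C[C@H]1C2(C)C | intermediate
7 | 2-[(1S,2R,5R)-2-ethenyl-6,6-dimethylbicyclo[3.1.1]heptan-2-yl]acetic acid | OC(=O)C[C@@]1(C=C)CC[C@@H]2C[C@H]1C2(C)C | intermediate
8 | (E)-5-methylhex-3-en-2-one | CC(=O)/C=C/C(C)C | starting material
9 | (2R,3E)-5-methylhex-3-en-2-ol | C[C@@H](O)/C=C/C(C)C | intermediate
10 | (2R,3E)-5-methylhex-3-en-2-yl 2-[(1S,2R,5R)-2-ethenyl-6,6-dimethylbicyclo[3.1.1]heptan-2-yl]acetate | C[C@H](/C=C/C(C)C)OC(=O)C[C@@]1(C=C)CC[C@@H]2C[C@H]1C2(C)C | intermediate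
11 | trimethylsilyl ketene acetal of 10 (ketene acetal geometry not defined) | C[C@H](/C=C/C(C)C)OC(O[Si](C)(C)C)=C[C@@]1(C=C)CC[C@@H]2C[C@H]1C2(C)C | intermediate
12 | trimethylsilyl ester of 13 | C/C=C/[C@H](C(C)C)C(C(=O)O[Si](C)(C)C)[C@@]1(C=C)CC[C@@H]2C[C@H]1C2(C)C | intermediate
13 | (3S,4E)-2-[(1S,2R,5R)-2-ethenyl-6,6-dimethylbicyclo[3.1.1]heptan-2-yl]-3-(propan-2-yl)hex-4-enoic acid, C-2 epimer mixture | C/C=C/[C@H](C(C)C)C(C(=O)O)[C@@]1(C=C)CC[C@@H]2C[C@H]1C2(C)C | intermediate
14 | 6,6-dimethyl-3'-(propan-2-yl)spiro[bicyclo[3.1.1]heptane-2,1'-cyclopent[4]ene]-2'-carboxylic acid; C-2' on the CMe2-bridge face of pinane C-2, isopropyl cis to pinane C-3 across the five-membered ring, 2'-epimer mixture | OC(=O)C1[C@@H](C(C)C)C=C[C@@]12CC[C@@H]3C[C@H]2C3(C)C | intermediate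
15 | 6,6-dimethyl-3'-(propan-2-yl)spiro[bicyclo[3.1.1]heptane-2,1'-cyclopentane]-2'-carboxylic acid; stereochemistry as in 14, 2'-epimer mixture | OC(=O)C1[C@@H](C(C)C)CC[C@@]12CC[C@@H]3C[C@H]2C3(C)C | intermediate
16 | methyl isobutyrate | COC(=O)C(C)C | starting material
17 | propionyl chloride | CCC(=O)Cl | starting material
18 | methyl 2,2-dimethyl-3-oxopentanoate | CCC(=O)C(C)(C)C(=O)OC | intermediate
19 | acid chloride of 15, 2'-epimer mixture | ClC(=O)C1[C@@H](C(C)C)CC[C@@]12CC[C@@H]3C[C@H]2C3(C)C | intermediate
20 | methyl 2,2,4-trimethyl-3,5-dioxo-5-[6,6-dimethyl-3'-(propan-2-yl)spiro[bicyclo[3.1.1]heptane-2,1'-cyclopentan]-2'-yl]pentanoate, epimer mixture at C-4 and C-2' | COC(=O)C(C)(C)C(=O)C(C)C(=O)C1[C@@H](C(C)C)CC[C@@]12CC[C@@H]3C[C@H]2C3(C)C | intermediate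
21 | 4''-hydroxy-3'',5'',5'',6,6-pentamethyl-3'-(propan-2-yl)dispiro[bicyclo[3.1.1]heptane-2,1'-cyclopentane-2',1''-cyclohex[3]ene]-2'',6''-dione (one enol tautomer of the cyclic 1,3,5-trione; configuration as in 22) | OC1=C(C)C(=O)[C@@]2(C(=O)C1(C)C)[C@@H](C(C)C)CC[C@@]21CC[C@@H]2C[C@H]1C2(C)C | intermediate
22 | CNP0307059.1, 4''-methoxy-3'',5'',5'',6,6-pentamethyl-3'-(propan-2-yl)dispiro[bicyclo[3.1.1]heptane-2,1'-cyclopentane-2',1''-cyclohex[3]ene]-2'',6''-dione; spiro carbon 2' on the CMe2-bridge face of the pinane, CMe2-flanked carbonyl trans and enone carbonyl cis to the 3'-isopropyl group, isopropyl cis to pinane C-3 | COC1=C(C)C(=O)[C@@]2(C(=O)C1(C)C)[C@@H](C(C)C)CC[C@@]21CC[C@@H]2C[C@H]1C2(C)C | target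

Total step count: 12. Longest linear sequence: 10 steps (steps 1, 2, 3, 4, 6, 7, 8, 10, 11, 12).

Steps most likely to fail

Step 11. The second stage may stall at the diketonate, because deprotonation of the hindered methine and attack on the neopentyl-type ester are both slow. The acylation at the enolate carbon may also be insufficiently face-selective. The fallback sets out from acid 15 and replaces the kinetic dianion closure by an enol lactone isomerisation under thermodynamic control. Acid 15 with EtLi (2.2 equiv, Et2O, 0 °C) should give the ethyl ketone F1. Soft enolisation of its CH2 group (MgBr2·OEt2, iPr2NEt, CH2Cl2) and reaction with dimethylmalonyl dichloride should give, by C-acylation then O-acylation, the 3,3,5-trimethylpyran-2,4-dione enol lactone F2. NaOMe in refluxing MeOH should then open the lactone and re-close it at carbon (the classical enol lactone to cyclic 1,3-dione rearrangement), with the ring closure reversible until the trione enolate forms, to rejoin the route at 21.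

Step 12. Etherification may be slow at the hindered vinylogous acid, or methylation may occur at the enol carbonyl next to the spiro carbon. The fallback sets out from 21 and fixes the position in two stages. Oxalyl chloride with catalytic DMF in CH2Cl2 should activate the less hindered enol oxygen and give the vinylogous acid chloride F3, with chlorine on the carbon next to CMe2. NaOMe in MeOH at 0 °C should then replace chloride by addition–elimination at that same carbon and rejoin the route at 22.

Step 2. The condensation may remain incomplete because the ketone is shielded by the bridgehead and the CMe2 bridge, with enolisation and self-aldol reaction competing. The fallback sets out from 3. Horner–Wadsworth–Emmons olefination (NaH, (EtO)2P(O)CH2CO2Et, THF, reflux) should give ethyl nopinylideneacetate F4. Conjugate addition of the vinylcopper–BF3 reagent (CH2=CHMgBr, CuBr·SMe2, BF3·OEt2, THF, −78 °C), again from the CH2-bridge face, should give ethyl ester F5. Saponification (LiOH, THF/H2O, 50 °C) rejoins the route at acid 7.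

Further compounds
F1 | step 11 | 1-[6,6-dimethyl-3'-(propan-2-yl)spiro[bicyclo[3.1.1]heptane-2,1'-cyclopentan]-2'-yl]propan-1-one (2'-epimer mixture) | CCC(=O)C1[C@@H](C(C)C)CC[C@@]12CC[C@@H]3C[C@H]2C3(C)C
F2 | step 11 | 6-[6,6-dimethyl-3'-(propan-2-yl)spiro[bicyclo[3.1.1]heptane-2,1'-cyclopentan]-2'-yl]-3,3,5-trimethyl-2H-pyran-2,4(3H)-dione (2'-epimer mixture) | CC1=C(OC(=O)C(C)(C)C1=O)C1[C@@H](C(C)C)CC[C@@]12CC[C@@H]3C[C@H]2C3(C)C
F3 | step 12 | 4''-chloro-3'',5'',5'',6,6-pentamethyl-3'-(propan-2-yl)dispiro[bicyclo[3.1.1]heptane-2,1'-cyclopentane-2',1''-cyclohex[3]ene]-2'',6''-dione (configuration as in 22) | ClC1=C(C)C(=O)[C@@]2(C(=O)C1(C)C)[C@@H](C(C)C)CC[C@@]21CC[C@@H]2C[C@H]1C2(C)C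
F4 | step 2 | ethyl 2-[(1S,5R)-6,6-dimethylbicyclo[3.1.1]heptan-2-ylidene]acetate (E/Z mixture) | CCOC(=O)C=C1CC[C@@H]2C[C@H]1C2(C)C
F5 | step 2 | ethyl 2-[(1S,2R,5R)-2-ethenyl-6,6-dimethylbicyclo[3.1.1]heptan-2-yl]acetate | CCOC(=O)C[C@@]1(C=C)CC[C@@H]2C[C@H]1C2(C)C
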